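The numbers in the tables are calculated with made-up constants.

At 3.0 h, the time you want read, your hunch has the flask holding its first pace, which would give 90.0 %; we read the run differently.

- larch: electrophile 0.23 M; nucleophile 0.207 M; protic impurity 0.23 M; the very flask that is asked about, followed so far
- flask: electrophile 0.23 M; nucleophile 0.207 M; protic impurity 0.230 M; time 3.0 h

larch run (percent of the electrophile charged)

| time / min | electrophile / % | product / % |
|---|---|---|
| 2.00 | 99 | 2 |
| 6.00 | 98 | 6 |
| 10.0 | 96 | 7 |
| 15.0 | 92 | 10 |
| 20.0 | 88 | 10 |
| 30.0 | 85 | 14 |
| 40.0 | 83 | 15 |

(scatter of a reading: 1.5 percentage points)

- the analysis behind the earlier runs scatters by 1.5 percentage points, standard deviation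
- the earlier runs do not show how much of nucleophile is bound; that part of a forecast is a guess

1. part of the electrophile that has reacted at 3.0 h
2. share of the unused nucleophile that is free and not bound as protonated nucleophile, at 3.0 h

Larch is this very flask, followed for 40.0 min. Product gained 10 % by 20.0 min, but only 5 percentage points over the next window of the same length. We take this as a pace falling by a constant factor per window, assume free nucleophile, the limiting reagent, is what is disappearing, and work in powers of ten:

decade time = window / lg(first gain / second gain) = 66.4 min

run-out conversion = first gain / (1 − second gain / first gain) = 20.0 %

The run-out conversion is the sum of all gains if each window gives the same fraction of the one before. Since 3.0 h is 2.71 decade times, longer than one, we commit to it for the flask. With a scatter of 1.5 points on each reading it remains a reading, and the free share of nucleophile stays a guess. With the decade time and the other charges held, we expect the run-out conversion to follow c(nucleophile) as charged.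

The forecast stands above our number, at 26 % with 12 % free, holding that “If binding is reversible, some free nucleophile remains and the reaction keeps creeping”.

The flask gives 23.6 % reacted and 7.96 % free, 3.6 points above our run-out conversion, with free nucleophile at 2.07 % of its charge.

    electrophile + nucleophile → acid set free + product (k = 0.0360 M⁻¹ min⁻¹)
    nucleophile + acid set free ⇌ protonated nucleophile, settled at all times (K = 2400 M⁻¹)
    nucleophile + protic impurity → quenched reagent (k = 0.0750 M⁻¹ min⁻¹)

A neighbour flask charged with 0.83 M of nucleophile holds 4.01 times the charge, so with the decade time held the run-out conversion scales to 80.2 %; that neighbour stands at 87.8 % reacted, with 24 % of its nucleophile still free and 1.2 % of its protic impurity left.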